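The constants were set for the occasion; what happens was integrated by code.

Look at the acid first.

substrate 0.018 M; acid 0.0540 mM; time 15 h

    substrate + acid → weak acid + acid + product (k1 = 2530 M⁻¹ h⁻¹)
    weak acid ⇌ conjugate base + acid, settled at all times (K2 = 7.9 × 10⁻¹⁰ M)
    substrate → weak acid + product (k3 = 0.0212 h⁻¹)
    crystals ⇌ weak acid, rate k4*(cs4 - [weak acid]) while solid is left; crystals form when [weak acid] > cs4 (cs4 = 0.26 mM, k4 = 0.795 h⁻¹)

- acid is the free proton; pH is minus the decimal logarithm of its molar concentration
- what is said of weak acid includes crystals
- crystals is a solid; its amount is given per volume of the solution
- run time (flask): 15 h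

- part of the substrate that has reacted at 15 h
- pH of the solution at 15 h

In this flask substrate is lost by step 1, with acid, and by step 3, without it. Both are first order in substrate, so dividing one rate by the other removes substrate and time and leaves the ratio S, the rate of step 1 over that of step 3, k₁[acid]/k₃, here 6.44 at the charged acid, which makes step 1 the faster.

Step 1 gives back the acid it uses and the dissociation of weak acid adds to it, so the charge is a floor on acid. At that floor substrate falls in a pseudo-first-order decay with constant k₃(1+S), and over 15 h we get a lower bound of 90.6% on c, the part of the substrate that has reacted. For the upper bound we let the whole substrate charge stand as dissolved weak acid, which holds acid under 0.0543 mM, so c stays under 90.7% and the pH lies at most 0.00211 below that of the charge.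

The forecast gives 90.6%, between 90% and 91.2%, and pH 4.27, between 4.26 and 4.28, holding that “the proton concentration stays near” its charge. Its c matches our lower bound to the digits shown, and its range is wider than our bracket on both sides.

The simulation gives 90.6% reacted, with 9.4% of the substrate left, and pH 4.27, and the ratio of the two steps reads 6.4 just after the start and 6.4 at 15.0 h. In a neighbouring flask charged with 3.2 × 10⁻⁵ M of acid, the rest as before, S falls to 3.82, and k₃(1+S) over the same time gives c = 78.4%. The simulation of that neighbouring flask leaves 22% of the substrate, so 78.4% has reacted.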